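**Plan**

1. Numbering (germacrane type, also used in the names): C10 = methyl-bearing ether carbon (methyl C14), C1/C2 = CH2, C3=C4 with the C15 methyl ester on C4, C5 = ether CH, C6 = lactone O–CH, C7 = CH carrying C11(=C13)–C12, C8 = acyloxy CH, C9 = CH2, O11 = ether bridge; ring A = O11/C10/C1–C5, ring B = O11/C5–C10; "nor" prefixes mark C11–C13 not yet present.
2. Retrosynthetic cuts, in order: the O8 ester; the C12–O6 lactone bond and C11=C13 (C12 returns to O8 as an ethyl acetal); C7–C11 together with C6–O (radical cyclisation–oxygenation of an O8 bromoacetal across C6=C7); C4–C5 (enol silane onto the ring B oxocarbenium ion); C6=C7 (metathesis); O11–C5 (acrolein acetal of a linalool-derived tertiary alcohol).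
3. Enabling feature: on C7 the C11 branch is cis to O8 and trans to O6, and C6=C7 sits in ring B next to C8; a C11 radical tethered through O8 must therefore add to C7 on the O8 face (cis-fused O8–C12–C11–C7–C8 ring) and leaves the C6 radical open to oxygen on the other face.
4. Forward order: ring B closes first (metathesis), ring A second (bridging C4–C5 alkylation, then enol triflate reduction to the enoate), the acetal ring third (key step); C12 is then moved from O8 to O6 through a dithiane, O8 is acylated, and methylenation, oxidation and lactonisation finish the target.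
5. Stereochemistry: C10 from (S)-linalool; C5 forced by the bridge; C8 by exo hydride addition to the bicyclic enone; C7 and C6 relayed from C8 in the key step; the acyl carbinol from (R)-2-methylglycidol.

Key step: step 16

Assumption: (S)-(+)-linalool of high enantiomeric purity is taken as commercially available; centres that are destroyed or reset later (C8 before step 14, the acetal carbons, C4 in 13, C11 in 32) are carried as epimer mixtures and written without a stereodescriptor in the SMILES.

**Route**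

Step 1
Reactants: 1 (S)-linalool
Product: 3 (3S)-3,7-dimethyloct-6-ene-1,3-diol, via B-alkyl-9-borabicyclononane 2 (not isolated)
Conditions: 9-borabicyclo[3.3.1]nonane (2.2 equiv), THF, 0 °C → rt; then NaOH, H2O2, 0 °C → rt
Reagents that add atoms: hydrogen peroxide, OO
Why: Hydroboration–oxidation: the bulky borane adds anti-Markovnikov to the monosubstituted vinyl group much faster than to the trisubstituted alkene, so C8 becomes a primary alcohol and the C10 carbinol centre taken from linalool is not touched.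

Step 2
Reactants: 3 (3S)-3,7-dimethyloct-6-ene-1,3-diol
Product: 4 (3S)-3-hydroxy-3,7-dimethyloct-6-enal
Conditions: TEMPO (10 mol %), PhI(OAc)2, CH2Cl2, rt; used crude
Reagents that add atoms: none
Why: TEMPO/PhI(OAc)2 oxidation of a primary alcohol stops at the aldehyde, leaves the tertiary alcohol alone and is close to neutral, which spares the β-hydroxy aldehyde from dehydration or retro-aldol cleavage.

Step 3
Reactants: 4 (3S)-3-hydroxy-3,7-dimethyloct-6-enal
Product: 5 (5S)-5,9-dimethyldeca-1,8-diene-3,5-diol as both C3 epimers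
Conditions: CH2=CHMgBr (3 equiv), THF, −78 °C
Reagents that add atoms: vinylmagnesium bromide, C=C[Mg]Br
Why: Grignard 1,2-addition (the first equivalent is spent on the O–H) builds the C7–C8 bond; the remote quaternary C10 gives no useful 1,3-induction, so both C8 epimers (C3 of this name) are carried until C8 is reset in steps 13 and 14.

Step 4
Reactants: 5 (5S)-5,9-dimethyldeca-1,8-diene-3,5-diol
Product: 6 (5S)-3-(tert-butyldimethylsilyloxy)-5,9-dimethyldeca-1,8-dien-5-ol
Conditions: t-BuMe2SiCl, imidazole, DMF, 0 °C → rt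
Reagents that add atoms: tert-butyldimethylsilyl chloride, CC(C)(C)[Si](C)(C)Cl
Why: Silyl ether formation with the bulky chlorosilane is selective for the secondary allylic alcohol over the tertiary one, which leaves O11–H free for acetal formation.

Step 5
Reactants: 6 (5S)-3-(tert-butyldimethylsilyloxy)-5,9-dimethyldeca-1,8-dien-5-ol; 7 methoxyallene
Product: 8 (5S)-3-(tert-butyldimethylsilyloxy)-5-(1-methoxyprop-2-enyloxy)-5,9-dimethyldeca-1,8-diene
Conditions: 7 (2 equiv), Pd(OAc)2 (5 mol %), Ph2P(CH2)3PPh2 (7 mol %), Et3N, MeCN, rt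
Reagents that add atoms: none
Why: Palladium-catalysed hydroalkoxylation of an alkoxyallene (alcohol addition to an alkoxy-π-allyl palladium species at its oxygen-bearing carbon) gives the acrolein mixed acetal under basic conditions; the new acetal centre C5 is a mixture that is planarised in step 9.

Step 6
Reactants: 8 (5S)-3-(tert-butyldimethylsilyloxy)-5-(1-methoxyprop-2-enyloxy)-5,9-dimethyldeca-1,8-diene
Product: 9 (7S)-5-(tert-butyldimethylsilyloxy)-2-methoxy-7-methyl-7-(4-methylpent-3-enyl)-2,5,6,7-tetrahydrooxepine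
Conditions: RuCl2(=CHPh)(PCy3)(H2IMes) (second-generation Grubbs catalyst, 5 mol %), CH2Cl2 (5 mM), 40 °C
Reagents that add atoms: none
Why: Ring-closing metathesis between the two monosubstituted alkenes closes the seven-membered ring B at C6=C7 with loss of ethene, helped by the quaternary C10 and faster than any engagement of the trisubstituted prenyl alkene.

Step 7
Reactants: 9 (7S)-5-(tert-butyldimethylsilyloxy)-2-methoxy-7-methyl-7-(4-methylpent-3-enyl)-2,5,6,7-tetrahydrooxepine
Product: 10 methyl 3-[(2S)-4-(tert-butyldimethylsilyloxy)-7-methoxy-2-methyl-2,3,4,7-tetrahydrooxepin-2-yl]propanoate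
Conditions: O3, NaOH (2.5 M in MeOH), CH2Cl2, −78 °C, ozone dosed to consumption of 9
Reagents that add atoms: ozone, [O-][O+]=O; methanol, CO
Why: Ozonolysis in methanolic NaOH (direct ester-forming ozonolysis) cleaves the electron-rich trisubstituted alkene in preference to the ring alkene flanked by two allylic C–O bonds and gives the C3 methyl ester in one operation, the basic medium protecting the acid-labile acetal.

Step 8
Reactants: 10 methyl 3-[(2S)-4-(tert-butyldimethylsilyloxy)-7-methoxy-2-methyl-2,3,4,7-tetrahydrooxepin-2-yl]propanoate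
Product: 11 methyl 5-[(2S)-4-(tert-butyldimethylsilyloxy)-7-methoxy-2-methyl-2,3,4,7-tetrahydrooxepin-2-yl]-3-oxopentanoate
Conditions: CH3CO2Me (3 equiv), LiN(i-Pr)2 (3.1 equiv), THF, −78 °C; then 10, −78 → −20 °C
Reagents that add atoms: methyl acetate, CC(=O)OC
Why: Crossed Claisen condensation of the methyl ester with excess lithium enolate of methyl acetate adds C4 and C15 and is driven by deprotonation of the β-keto ester that forms.

Step 9
Reactants: 11 methyl 5-[(2S)-4-(tert-butyldimethylsilyloxy)-7-methoxy-2-methyl-2,3,4,7-tetrahydrooxepin-2-yl]-3-oxopentanoate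
Product: 13 methyl (5S,10S)-8-(tert-butyldimethylsilyloxy)-5,10-epoxy-3-oxo-11,12,13-trinorgermacr-6-en-15-oate, via enol silane 12 (not isolated)
Conditions: Me3SiOTf (2.5 equiv), i-Pr2NEt (1.2 equiv), CH2Cl2 (5 mM), −78 → −20 °C
Reagents that add atoms: none
Why: One-pot enol silane formation and intramolecular Mukaiyama-type alkylation of the ring B allylic oxocarbenium ion (the oxa-bridging closure known from β-keto ester enol silane/oxocarbenium annulations) forms C4–C5 and ring A through a seven-membered closure; because the nucleophile hangs from C10 it can reach C5 only on its own face, so C5 is set cis-bridged (5S) whatever the acetal or C8 configuration, while C4 stays a mixture that disappears in step 10.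

Step 10
Reactants: 13 methyl (5S,10S)-8-(tert-butyldimethylsilyloxy)-5,10-epoxy-3-oxo-11,12,13-trinorgermacr-6-en-15-oate
Product: 14 methyl (5S,10S)-8-(tert-butyldimethylsilyloxy)-5,10-epoxy-3-(trifluoromethylsulfonyloxy)-11,12,13-trinorgermacra-3,6-dien-15-oate
Conditions: Tf2O, i-Pr2NEt, CH2Cl2, −78 °C
Reagents that add atoms: trifluoromethanesulfonic anhydride, O=S(=O)(OS(=O)(=O)C(F)(F)F)C(F)(F)F
Why: Enol triflate formation by O-sulfonylation of the β-keto ester enolate fixes the double bond between C3 and the doubly activated C4 and removes the C4 stereocentre.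

Step 11
Reactants: 14 methyl (5S,10S)-8-(tert-butyldimethylsilyloxy)-5,10-epoxy-3-(trifluoromethylsulfonyloxy)-11,12,13-trinorgermacra-3,6-dien-15-oate
Product: 15 methyl (5S,10S)-8-(tert-butyldimethylsilyloxy)-5,10-epoxy-11,12,13-trinorgermacra-3,6-dien-15-oate
Conditions: Pd(OAc)2 (5 mol %), PPh3 (10 mol %), HCO2H, Bu3N, DMF, 60 °C
Reagents that add atoms: none
Why: Palladium-catalysed formate reduction of the vinyl triflate replaces OTf by H and gives the ring A enoate, whose geometry is fixed by the ring; the allylic silyl ether and the bridging ether are inert.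

Step 12
Reactants: 15 methyl (5S,10S)-8-(tert-butyldimethylsilyloxy)-5,10-epoxy-11,12,13-trinorgermacra-3,6-dien-15-oate
Product: 16 methyl (5S,10S)-5,10-epoxy-8-hydroxy-11,12,13-trinorgermacra-3,6-dien-15-oate as both C8 epimers
Conditions: Bu4NF, THF, 0 °C → rt
Reagents that add atoms: none
Why: Fluoride-mediated cleavage of the silyl ether frees the allylic C8 alcohols without touching the ester or the bridging ether.

Step 13
Reactants: 16 methyl (5S,10S)-5,10-epoxy-8-hydroxy-11,12,13-trinorgermacra-3,6-dien-15-oate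
Product: 17 methyl (5S,10S)-5,10-epoxy-8-oxo-11,12,13-trinorgermacra-3,6-dien-15-oate
Conditions: Dess–Martin periodinane, NaHCO3, CH2Cl2, 0 °C → rt
Reagents that add atoms: none
Why: Dess–Martin oxidation of the allylic alcohol merges both C8 epimers into one enone under buffered conditions that should not open the β-alkoxy ketone.

Step 14
Reactants: 17 methyl (5S,10S)-5,10-epoxy-8-oxo-11,12,13-trinorgermacra-3,6-dien-15-oate
Product: 18 methyl (5S,8R,10S)-5,10-epoxy-8-hydroxy-11,12,13-trinorgermacra-3,6-dien-15-oate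
Conditions: NaBH4, CeCl3·7H2O, MeOH, −78 °C
Reagents that add atoms: none
Why: Luche 1,2-reduction: hydride should reach the C8 carbonyl from the exo face of the folded oxa-bridged bicycle (the side of the O11 bridge, away from the C1–C4 bridge), which places O8 endo (8R) as the tether needs, and the conjugated C15 ester is not reduced.

Step 15
Reactants: 18 methyl (5S,8R,10S)-5,10-epoxy-8-hydroxy-11,12,13-trinorgermacra-3,6-dien-15-oate; 19 ethyl vinyl ether
Product: 20 methyl (5S,8R,10S)-8-(2-bromo-1-ethoxyethoxy)-5,10-epoxy-11,12,13-trinorgermacra-3,6-dien-15-oate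
Conditions: N-bromosuccinimide, 19 (3 equiv), CH2Cl2, −40 → 0 °C
Reagents that add atoms: N-bromosuccinimide, O=C1CCC(=O)N1Br
Why: Bromoetherification of the enol ether by the allylic alcohol (Ueno–Stork bromoacetal formation) puts C11 and C12 on O8; the enol ether is far more reactive toward the bromonium source than the ring alkenes, and the acetal carbon forms as an inconsequential epimer mixture.

Step 16
Reactants: 20 methyl (5S,8R,10S)-8-(2-bromo-1-ethoxyethoxy)-5,10-epoxy-11,12,13-trinorgermacra-3,6-dien-15-oate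
Product: 22 methyl (5R,6S,7S,8R,10S)-12-ethoxy-6-hydroxy-5,10:8,12-diepoxy-13-norgermacr-3-en-15-oate, via C6 hydroperoxide 21 (not isolated)
Conditions: Bu3SnH (1.5 equiv, syringe pump), dry air sparge, toluene (10 mM), 0 °C → rt; then PPh3, rt
Reagents that add atoms: dioxygen, O=O
Why: Bromine abstraction by the tin radical gives the primary C11 radical held on O8 by the acetal; it adds to C7 of the C6=C7 alkene, the secondary C6 radical is captured by O2, the peroxyl radical takes hydrogen from Bu3SnH to give hydroperoxide 21, and PPh3 reduces this to alcohol 22. The closest known reaction type is the Ueno–Stork haloacetal cyclisation run under air (oxygenative radical cyclisation). The new five-membered acetal ring closes in the 5-exo-trig mode and can only be cis-fused, so C7 receives C11 on the endo face that carries O8 and its configuration is relayed from C8. C6 is controlled by the new ring on C7 and by the fold of the bicycle: O2 should approach the open exo face, anti to C11, which gives the O6/C11 trans relation needed for the lactone. The step needs cyclisation to outrun oxygen capture of the uncyclised radical, which the fast haloacetal closure onto a cis ring alkene held next to the tether, the low stationary Bu3SnH concentration and the use of air in place of pure O2 should secure; 6-endo closure and attack on the remote, electron-poor C3=C4 enoate should not compete. The acetal carbon C12 stays an epimer mixture that is removed in step 18.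

Step 17
Reactants: 22 methyl (5R,6S,7S,8R,10S)-12-ethoxy-6-hydroxy-5,10:8,12-diepoxy-13-norgermacr-3-en-15-oate
Product: 23 methyl (5R,6S,7R,8R,10S)-6-(tert-butyldimethylsilyloxy)-12-ethoxy-5,10:8,12-diepoxy-13-norgermacr-3-en-15-oate
Conditions: t-BuMe2SiOTf, 2,6-lutidine, CH2Cl2, −78 °C
Reagents that add atoms: tert-butyldimethylsilyl trifluoromethanesulfonate, CC(C)(C)[Si](C)(C)OS(=O)(=O)C(F)(F)F
Why: Silyl ether formation on the exo C6 alcohol at low temperature is faster than any activation of the acetal by the silyl triflate and protects O6 for the transfer of C12 from O8 to O6.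

Step 18
Reactants: 23 methyl (5R,6S,7R,8R,10S)-6-(tert-butyldimethylsilyloxy)-12-ethoxy-5,10:8,12-diepoxy-13-norgermacr-3-en-15-oate
Product: 24 methyl (5R,6S,7R,8R,10S)-6-(tert-butyldimethylsilyloxy)-5,10-epoxy-8-hydroxy-12,12-(propane-1,3-diyldisulfanediyl)-13-norgermacr-3-en-15-oate
Conditions: HS(CH2)3SH, BF3·OEt2, CH2Cl2, −40 °C
Reagents that add atoms: propane-1,3-dithiol, SCCCS
Why: Lewis-acid transthioacetalisation of the 2-alkoxytetrahydrofuran opens the acetal ring to a 1,3-dithiane, which frees O8–H irreversibly while C12 stays masked at the aldehyde level and both acetal epimers converge.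

Step 19
Reactants: 25 (R)-2-methylglycidol
Product: 26 (2S)-2-methylbut-3-ene-1,2-diol
Conditions: Me3S+ I− (3.5 equiv), n-BuLi (3.4 equiv), THF, −10 °C → rt
Reagents that add atoms: trimethylsulfonium iodide, C[S+](C)C.[I-]
Why: Epoxide to one-carbon-homologated allylic alcohol conversion with excess dimethylsulfonium methylide (ylide opening at the CH2 terminus, then elimination of Me2S) makes the vinyl carbinol without touching the quaternary centre, which keeps its spatial arrangement (the descriptor becomes S only because the ranks of the two carbon arms change).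

Step 20
Reactants: 26 (2S)-2-methylbut-3-ene-1,2-diol
Product: 27 (2S)-2-hydroxy-2-methylbut-3-enoic acid
Conditions: TEMPO (5 mol %), NaClO2, NaOCl (2 mol %), phosphate buffer pH 6.7, MeCN, 35 °C
Reagents that add atoms: sodium chlorite, [Na+].[O-]Cl=O
Why: TEMPO-catalysed chlorite oxidation takes the primary alcohol to the carboxylic acid at near-neutral pH, the tertiary allylic alcohol and the vinyl group being inert.

Step 21
Reactants: 27 (2S)-2-hydroxy-2-methylbut-3-enoic acid
Product: 29 (2S)-2-methyl-2-(triethylsilyloxy)but-3-enoic acid, via bis-silyl derivative 28 (not isolated)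
Conditions: Et3SiOTf (2.3 equiv), 2,6-lutidine, CH2Cl2, 0 °C; then K2CO3, MeOH/H2O, 0 °C, acidified to pH 4
Reagents that add atoms: triethylsilyl trifluoromethanesulfonate, CC[Si](CC)(CC)OS(=O)(=O)C(F)(F)F
Why: Silylation of both the tertiary hydroxyl and the carboxyl group followed by mild basic cleavage of the labile silyl ester leaves the silyl-protected acid, so the acid cannot esterify itself in the coupling.

Step 22
Reactants: 24 methyl (5R,6S,7R,8R,10S)-6-(tert-butyldimethylsilyloxy)-5,10-epoxy-8-hydroxy-12,12-(propane-1,3-diyldisulfanediyl)-13-norgermacr-3-en-15-oate; 29 (2S)-2-methyl-2-(triethylsilyloxy)but-3-enoic acid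
Product: 30 methyl (5R,6S,7R,8R,10S)-6-(tert-butyldimethylsilyloxy)-5,10-epoxy-8-[(2S)-2-methyl-2-(triethylsilyloxy)but-3-enoyloxy]-12,12-(propane-1,3-diyldisulfanediyl)-13-norgermacr-3-en-15-oate
Conditions: 2-methyl-6-nitrobenzoic anhydride, DMAP, Et3N, CH2Cl2, rt → 40 °C
Reagents that add atoms: none
Why: Shiina esterification (activation of the acid by 2-methyl-6-nitrobenzoic anhydride and DMAP) is suited to joining a hindered acid to a hindered secondary alcohol, and neither stereocentre takes part.

Step 23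
Reactants: 30 methyl (5R,6S,7R,8R,10S)-6-(tert-butyldimethylsilyloxy)-5,10-epoxy-8-[(2S)-2-methyl-2-(triethylsilyloxy)but-3-enoyloxy]-12,12-(propane-1,3-diyldisulfanediyl)-13-norgermacr-3-en-15-oate
Product: 31 methyl (5R,6S,7R,8R,10S)-6-(tert-butyldimethylsilyloxy)-5,10-epoxy-8-[(2S)-2-methyl-2-(triethylsilyloxy)but-3-enoyloxy]-12-oxo-13-norgermacr-3-en-15-oate
Conditions: MeI, CaCO3, MeCN/H2O (9:1), 40 °C
Reagents that add atoms: water, O
Why: Alkylative hydrolysis of the dithiane (S-methylation, then attack of water) under buffered neutral conditions unmasks the C12 aldehyde without harming the silyl ethers, esters or alkenes.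

Step 24
Reactants: 31 methyl (5R,6S,7R,8R,10S)-6-(tert-butyldimethylsilyloxy)-5,10-epoxy-8-[(2S)-2-methyl-2-(triethylsilyloxy)but-3-enoyloxy]-12-oxo-13-norgermacr-3-en-15-oate
Product: 33 methyl (5R,6S,7R,8R,10S)-6-(tert-butyldimethylsilyloxy)-5,10-epoxy-8-[(2S)-2-methyl-2-(triethylsilyloxy)but-3-enoyloxy]-12-oxogermacra-3,11(13)-dien-15-oate, via Mannich base 32 (not isolated)
Conditions: CH2=NMe2+ I−, Et3N, CH2Cl2, 0 °C → rt
Reagents that add atoms: N,N-dimethylmethyleneiminium iodide, C=[N+](C)C.[I-]
Why: Mannich reaction of the aldehyde with the iminium salt followed by β-elimination of dimethylamine installs the C11=C13 methylene at the aldehyde stage, which avoids enolate chemistry on a lactone that would sit next to the O8 ester.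

Step 25
Reactants: 33 methyl (5R,6S,7R,8R,10S)-6-(tert-butyldimethylsilyloxy)-5,10-epoxy-8-[(2S)-2-methyl-2-(triethylsilyloxy)but-3-enoyloxy]-12-oxogermacra-3,11(13)-dien-15-oate
Product: 34 (5R,6S,7R,8R,10S)-6-(tert-butyldimethylsilyloxy)-5,10-epoxy-15-methoxy-8-[(2S)-2-methyl-2-(triethylsilyloxy)but-3-enoyloxy]-15-oxogermacra-3,11(13)-dien-12-oic acid
Conditions: NaClO2, NaH2PO4, 2-methylbut-2-ene, t-BuOH/H2O, 0 °C → rt
Reagents that add atoms: sodium chlorite, [Na+].[O-]Cl=O
Why: Pinnick oxidation converts the α-methylene aldehyde into the acid chemoselectively, with 2-methylbut-2-ene scavenging HOCl so that the alkenes are spared.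

Step 26
Reactants: 34 (5R,6S,7R,8R,10S)-6-(tert-butyldimethylsilyloxy)-5,10-epoxy-15-methoxy-8-[(2S)-2-methyl-2-(triethylsilyloxy)but-3-enoyloxy]-15-oxogermacra-3,11(13)-dien-12-oic acid
Product: 36 methyl (5R,6S,7R,8R,10S)-5,10-epoxy-8-[(2S)-2-hydroxy-2-methylbut-3-enoyloxy]germacra-3,11(13)-dien-12,6-olid-15-oate, via seco hydroxy acid 35 (not isolated)
Conditions: HF·pyridine, THF, 0 °C → rt
Reagents that add atoms: none
Why: Fluoride-mediated removal of both silyl ethers frees O6–H, which should close the γ-lactone onto the C12 acid in the acidic medium (lactonisation); the trans ring fusion follows from the C6 and C7 configurations set in step 16, and because O8 is blocked as the ester only the 6,12-lactone can form.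

**Compound list**

1 | (S)-linalool, (3S)-3,7-dimethylocta-1,6-dien-3-ol | C=C[C@](O)(C)CCC=C(C)C | starting material
2 | B-[(3R)-3-hydroxy-3,7-dimethyloct-6-enyl]-9-borabicyclo[3.3.1]nonane | CC(C)=CCC[C@](C)(O)CCB1C2CCCC1CCC2 | intermediate
3 | (3S)-3,7-dimethyloct-6-ene-1,3-diol | OCC[C@](O)(C)CCC=C(C)C | intermediate
4 | (3S)-3-hydroxy-3,7-dimethyloct-6-enal | O=CC[C@](O)(C)CCC=C(C)C | intermediate
5 | (3RS,5S)-5,9-dimethyldeca-1,8-diene-3,5-diol (C3 = C8 of the plan, both epimers) | C=CC(O)C[C@](O)(C)CCC=C(C)C | intermediate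
6 | (3RS,5S)-3-(tert-butyldimethylsilyloxy)-5,9-dimethyldeca-1,8-dien-5-ol | C=CC(O[Si](C)(C)C(C)(C)C)C[C@](O)(C)CCC=C(C)C | intermediate
7 | methoxyallene, 1-methoxypropa-1,2-diene | C=C=COC | starting material
8 | (5S)-3-(tert-butyldimethylsilyloxy)-5-(1-methoxyprop-2-enyloxy)-5,9-dimethyldeca-1,8-diene (epimers at C3 and at the acetal carbon) | C=CC(O[Si](C)(C)C(C)(C)C)C[C@](OC(OC)C=C)(C)CCC=C(C)C | intermediate
9 | (7S)-5-(tert-butyldimethylsilyloxy)-2-methoxy-7-methyl-7-(4-methylpent-3-enyl)-2,5,6,7-tetrahydrooxepine (ring B acetal; epimers at C2 and C5) | COC1C=CC(O[Si](C)(C)C(C)(C)C)C[C@](C)(CCC=C(C)C)O1 | intermediate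
10 | methyl 3-[(2S)-4-(tert-butyldimethylsilyloxy)-7-methoxy-2-methyl-2,3,4,7-tetrahydrooxepin-2-yl]propanoate (epimers at C4 and C7) | COC1C=CC(O[Si](C)(C)C(C)(C)C)C[C@](C)(CCC(=O)OC)O1 | intermediate
11 | methyl 5-[(2S)-4-(tert-butyldimethylsilyloxy)-7-methoxy-2-methyl-2,3,4,7-tetrahydrooxepin-2-yl]-3-oxopentanoate | COC1C=CC(O[Si](C)(C)C(C)(C)C)C[C@](C)(CCC(=O)CC(=O)OC)O1 | intermediate
12 | methyl 5-[(2S)-4-(tert-butyldimethylsilyloxy)-7-methoxy-2-methyl-2,3,4,7-tetrahydrooxepin-2-yl]-3-(trimethylsilyloxy)pent-2-enoate (enol silane) | COC1C=CC(O[Si](C)(C)C(C)(C)C)C[C@](C)(CCC(O[Si](C)(C)C)=CC(=O)OC)O1 | intermediate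
13 | methyl (5S,10S)-8-(tert-butyldimethylsilyloxy)-5,10-epoxy-3-oxo-11,12,13-trinorgermacr-6-en-15-oate (cis-bridged 11-oxabicyclo[4.4.1]undecene; epimers at C4 and C8) | CC(C)(C)[Si](C)(C)OC1C[C@]2(C)CCC(=O)C(C(=O)OC)[C@@H](O2)C=C1 | intermediate
14 | methyl (5S,10S)-8-(tert-butyldimethylsilyloxy)-5,10-epoxy-3-(trifluoromethylsulfonyloxy)-11,12,13-trinorgermacra-3,6-dien-15-oate (C8 epimers) | CC(C)(C)[Si](C)(C)OC1C[C@]2(C)CCC(OS(=O)(=O)C(F)(F)F)=C(C(=O)OC)[C@@H](O2)C=C1 | intermediate
15 | methyl (5S,10S)-8-(tert-butyldimethylsilyloxy)-5,10-epoxy-11,12,13-trinorgermacra-3,6-dien-15-oate (C8 epimers) | CC(C)(C)[Si](C)(C)OC1C[C@]2(C)CCC=C(C(=O)OC)[C@@H](O2)C=C1 | intermediate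
16 | methyl (5S,10S)-5,10-epoxy-8-hydroxy-11,12,13-trinorgermacra-3,6-dien-15-oate (C8 epimers) | OC1C[C@]2(C)CCC=C(C(=O)OC)[C@@H](O2)C=C1 | intermediate
17 | methyl (5S,10S)-5,10-epoxy-8-oxo-11,12,13-trinorgermacra-3,6-dien-15-oate (ring B enone) | O=C1C[C@]2(C)CCC=C(C(=O)OC)[C@@H](O2)C=C1 | intermediate
18 | methyl (5S,8R,10S)-5,10-epoxy-8-hydroxy-11,12,13-trinorgermacra-3,6-dien-15-oate (O8 endo, on the face of ring B turned toward the C1–C4 bridge) | O[C@@H]1C[C@]2(C)CCC=C(C(=O)OC)[C@@H](O2)C=C1 | intermediate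
19 | ethyl vinyl ether | C=COCC | starting material
20 | methyl (5S,8R,10S)-8-(2-bromo-1-ethoxyethoxy)-5,10-epoxy-11,12,13-trinorgermacra-3,6-dien-15-oate (both acetal epimers) | CCOC(CBr)O[C@@H]1C[C@]2(C)CCC=C(C(=O)OC)[C@@H](O2)C=C1 | intermediate
21 | methyl (5R,6S,7R,8R,10S)-12-ethoxy-6-hydroperoxy-5,10:8,12-diepoxy-13-norgermacr-3-en-15-oate (C12 epimers) | CCOC3O[C@@H]1C[C@]2(C)CCC=C(C(=O)OC)[C@@H](O2)[C@@H](OO)[C@@H]1C3 | intermediate
22 | methyl (5R,6S,7S,8R,10S)-12-ethoxy-6-hydroxy-5,10:8,12-diepoxy-13-norgermacr-3-en-15-oate (2-ethoxytetrahydrofuran cis-fused at C7–C8, C11 endo, O6 exo; C12 epimers) | CCOC3O[C@@H]1C[C@]2(C)CCC=C(C(=O)OC)[C@@H](O2)[C@@H](O)[C@@H]1C3 | intermediate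
23 | methyl (5R,6S,7R,8R,10S)-6-(tert-butyldimethylsilyloxy)-12-ethoxy-5,10:8,12-diepoxy-13-norgermacr-3-en-15-oate (C12 epimers) | CCOC3O[C@@H]1C[C@]2(C)CCC=C(C(=O)OC)[C@@H](O2)[C@@H](O[Si](C)(C)C(C)(C)C)[C@@H]1C3 | intermediate
24 | methyl (5R,6S,7R,8R,10S)-6-(tert-butyldimethylsilyloxy)-5,10-epoxy-8-hydroxy-12,12-(propane-1,3-diyldisulfanediyl)-13-norgermacr-3-en-15-oate (C12 = C2 of a 1,3-dithiane) | O[C@@H]1C[C@]2(C)CCC=C(C(=O)OC)[C@@H](O2)[C@@H](O[Si](C)(C)C(C)(C)C)[C@@H]1CC3SCCCS3 | intermediate
25 | (R)-2-methylglycidol, [(2R)-2-methyloxiran-2-yl]methanol | C[C@@]1(CO)CO1 | starting material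
26 | (2S)-2-methylbut-3-ene-1,2-diol | C=C[C@](C)(O)CO | intermediate
27 | (2S)-2-hydroxy-2-methylbut-3-enoic acid | C=C[C@](C)(O)C(=O)O | intermediate
28 | triethylsilyl (2S)-2-methyl-2-(triethylsilyloxy)but-3-enoate | C=C[C@](C)(O[Si](CC)(CC)CC)C(=O)O[Si](CC)(CC)CC | intermediate
29 | (2S)-2-methyl-2-(triethylsilyloxy)but-3-enoic acid | C=C[C@](C)(O[Si](CC)(CC)CC)C(=O)O | intermediate
30 | methyl (5R,6S,7R,8R,10S)-6-(tert-butyldimethylsilyloxy)-5,10-epoxy-8-[(2S)-2-methyl-2-(triethylsilyloxy)but-3-enoyloxy]-12,12-(propane-1,3-diyldisulfanediyl)-13-norgermacr-3-en-15-oate | C=C[C@](C)(O[Si](CC)(CC)CC)C(=O)O[C@@H]1C[C@]2(C)CCC=C(C(=O)OC)[C@@H](O2)[C@@H](O[Si](C)(C)C(C)(C)C)[C@@H]1CC3SCCCS3 | intermediate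
31 | methyl (5R,6S,7R,8R,10S)-6-(tert-butyldimethylsilyloxy)-5,10-epoxy-8-[(2S)-2-methyl-2-(triethylsilyloxy)but-3-enoyloxy]-12-oxo-13-norgermacr-3-en-15-oate (C12 aldehyde) | C=C[C@](C)(O[Si](CC)(CC)CC)C(=O)O[C@@H]1C[C@]2(C)CCC=C(C(=O)OC)[C@@H](O2)[C@@H](O[Si](C)(C)C(C)(C)C)[C@@H]1CC=O | intermediate
32 | methyl (5R,6S,7R,8R,10S)-6-(tert-butyldimethylsilyloxy)-13-(dimethylamino)-5,10-epoxy-8-[(2S)-2-methyl-2-(triethylsilyloxy)but-3-enoyloxy]-12-oxogermacr-3-en-15-oate (Mannich base; C11 epimers) | C=C[C@](C)(O[Si](CC)(CC)CC)C(=O)O[C@@H]1C[C@]2(C)CCC=C(C(=O)OC)[C@@H](O2)[C@@H](O[Si](C)(C)C(C)(C)C)[C@@H]1C(CN(C)C)C=O | intermediate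
33 | methyl (5R,6S,7R,8R,10S)-6-(tert-butyldimethylsilyloxy)-5,10-epoxy-8-[(2S)-2-methyl-2-(triethylsilyloxy)but-3-enoyloxy]-12-oxogermacra-3,11(13)-dien-15-oate (α-methylene aldehyde) | C=C[C@](C)(O[Si](CC)(CC)CC)C(=O)O[C@@H]1C[C@]2(C)CCC=C(C(=O)OC)[C@@H](O2)[C@@H](O[Si](C)(C)C(C)(C)C)[C@@H]1C(=C)C=O | intermediate
34 | (5R,6S,7R,8R,10S)-6-(tert-butyldimethylsilyloxy)-5,10-epoxy-15-methoxy-8-[(2S)-2-methyl-2-(triethylsilyloxy)but-3-enoyloxy]-15-oxogermacra-3,11(13)-dien-12-oic acid | C=C[C@](C)(O[Si](CC)(CC)CC)C(=O)O[C@@H]1C[C@]2(C)CCC=C(C(=O)OC)[C@@H](O2)[C@@H](O[Si](C)(C)C(C)(C)C)[C@@H]1C(=C)C(=O)O | intermediate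
35 | (5R,6S,7S,8R,10S)-5,10-epoxy-6-hydroxy-8-[(2S)-2-hydroxy-2-methylbut-3-enoyloxy]-15-methoxy-15-oxogermacra-3,11(13)-dien-12-oic acid (seco hydroxy acid) | C=C[C@](C)(O)C(=O)O[C@@H]1C[C@]2(C)CCC=C(C(=O)OC)[C@@H](O2)[C@@H](O)[C@@H]1C(=C)C(=O)O | intermediate
36 | CNP0325750.1, methyl (5R,6S,7R,8R,10S)-5,10-epoxy-8-[(2S)-2-hydroxy-2-methylbut-3-enoyloxy]germacra-3,11(13)-dien-12,6-olid-15-oate | C=C[C@](C)(O)C(=O)O[C@@H]1C[C@]2(C)CCC=C(C(=O)OC)[C@@H](O2)[C@H]2OC(=O)C(=C)[C@@H]21 | target

**Step count and risks**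

Total step count: 26 (23 in the main line, 3 for the acid 29).
Longest linear sequence: 23 steps (steps 1–18 and 22–26, from 1).

Three steps most likely to fail:

Step 9 (bridging closure of ring A). What may go wrong: closure through a seven-membered transition state is slow, so the oxocarbenium ion is lost by proton loss, by hydride shift from C8 or by intermolecular reaction before C4 arrives. Fallback: setting out from 9, the oxocarbenium ion is trapped intermolecularly with the enol silane made in situ from trimethyl phosphonoacetate (Me3SiOTf, Et3N, CH2Cl2), which gives the C5 phosphonoacetate F1 as both C5 epimers. Selective ozonolysis of the prenyl alkene with PPh3 work-up gives the aldehyde F2. An intramolecular Horner–Wadsworth–Emmons reaction (LiCl, DBU, MeCN, high dilution) then closes ring A at C3=C4. Only the epimer with the phosphonoacetate cis to the C1 chain can bridge, so stereocontrol at C5 is traded for separation and the other half is given up. This path comes back to the route at 15.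

Step 16 (key step). What may go wrong: oxygen captures the C11 radical before it cyclises, or tin hydride reduces the C6 radical before oxygen arrives, so that open-chain or C6-deoxy material forms. Fallback: cyclisation and oxygenation are separated. Setting out from 18, N-iodosuccinimide and ethyl vinyl ether give the iodoacetal F3. Iodine-atom-transfer cyclisation (Et3B, trace air, benzene, rt) with no hydride present gives the cis-fused C6 iodide F4. The iodide is then converted into the alcohol by aerobic tin hydride hydroxylation (Bu3SnH, air, toluene; then PPh3), in which the C6 radical is formed only after the ring exists and is oxygenated on the exo face. This path comes back to the route at 22.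

Step 5 (acetal on the tertiary alcohol). What may go wrong: addition of the hindered tertiary alcohol to the alkoxy-π-allyl palladium species is slower than oligomerisation of the allene, so conversion stalls. Fallback: setting out from 6, acylation (acryloyl chloride, i-Pr2NEt, DMAP, CH2Cl2) gives the acrylate F5, ring-closing metathesis with RuCl2(=CHPh)(PCy3)(H2IMes) gives the seven-membered unsaturated lactone F6, i-Bu2AlH at −78 °C gives the lactol F7, and PPTS in methanol converts the lactol into the methyl acetal. This path comes back to the route at 9.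

Further compounds
F1 | step 9 | methyl 2-(dimethoxyphosphoryl)-2-[(7S)-5-(tert-butyldimethylsilyloxy)-7-methyl-7-(4-methylpent-3-enyl)-2,5,6,7-tetrahydrooxepin-2-yl]acetate (epimer mixture) | COC(=O)C(P(=O)(OC)OC)C1C=CC(O[Si](C)(C)C(C)(C)C)C[C@](C)(CCC=C(C)C)O1
F2 | step 9 | methyl 2-(dimethoxyphosphoryl)-2-[(7S)-5-(tert-butyldimethylsilyloxy)-7-methyl-7-(3-oxopropyl)-2,5,6,7-tetrahydrooxepin-2-yl]acetate (epimer mixture) | COC(=O)C(P(=O)(OC)OC)C1C=CC(O[Si](C)(C)C(C)(C)C)C[C@](C)(CCC=O)O1
F3 | step 16 | methyl (5S,8R,10S)-5,10-epoxy-8-(1-ethoxy-2-iodoethoxy)-11,12,13-trinorgermacra-3,6-dien-15-oate (acetal epimers) | CCOC(CI)O[C@@H]1C[C@]2(C)CCC=C(C(=O)OC)[C@@H](O2)C=C1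
F4 | step 16 | methyl 12-ethoxy-6-iodo-5,10:8,12-diepoxy-13-norgermacr-3-en-15-oate, configured as 22 at C5, C7, C8 and C10 (C6 and C12 epimers) | CCOC3O[C@@H]1C[C@]2(C)CCC=C(C(=O)OC)[C@@H](O2)C(I)[C@@H]1C3
F5 | step 5 | (5S)-3-(tert-butyldimethylsilyloxy)-5,9-dimethyldeca-1,8-dien-5-yl prop-2-enoate (C3 epimers) | C=CC(O[Si](C)(C)C(C)(C)C)C[C@](OC(=O)C=C)(C)CCC=C(C)C
F6 | step 5 | (7S)-5-(tert-butyldimethylsilyloxy)-7-methyl-7-(4-methylpent-3-enyl)-6,7-dihydrooxepin-2(5H)-one (C5 epimers) | O=C1C=CC(O[Si](C)(C)C(C)(C)C)C[C@](C)(CCC=C(C)C)O1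
F7 | step 5 | (7S)-5-(tert-butyldimethylsilyloxy)-7-methyl-7-(4-methylpent-3-enyl)-2,5,6,7-tetrahydrooxepin-2-ol (epimers at C2 and C5) | OC1C=CC(O[Si](C)(C)C(C)(C)C)C[C@](C)(CCC=C(C)C)O1
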